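**Plan**

- Retrosynthesis: the phthalide is opened by removing its carbonyl carbon (CO) and cutting C3–CH2 (aryl aldehyde + alkylzinc). The spiroketal is opened to a γ,γ′-dihydroxy ketone. The two C–C bonds C7–C8 and C9–C5 of ring B are then cut together (spiroketal locants: ring A = O1, C2, C3, C4, C5 with the side chain on C2; ring B = C5, O6, C7, C8, C9 with CH3 on C7).
- Enabling feature: in ring B the ethano unit C8–C9 lies between two oxygen-bearing carbons, carbinol-level C7 and ketone-level spiro C5 (a 1,4-dioxygenated pattern). Phenyl vinyl sulfone can therefore act as an ethylene unit that accepts at C8 and donates at C9, linking an α-oxygenated carbanion (C7) to the carbonyl carbon of the ring A lactone (C5).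
- Forward order: the ring A butyrolactone comes from the chiral pool and is chain-extended; the three-component union forms C7–C8 and C9–C5; the sulfonyl and carbamoyl helpers are removed; rings A and B close together as the spiroketal; the alkene terminus is joined to the aryl aldehyde; the phthalide ring is closed last by carbonylation.
- Stereochemistry: C2 from (R)-5-(hydroxymethyl)butyrolactone; C7 from (+)-sparteine-mediated lithiation of an O-ethyl carbamate; spiro C5 by acid equilibration, separation and recycling; phthalide C3 by ligand-controlled alkylzinc addition.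

Key step: step 4

Remark: the spiro centre of a 2,7-dialkyl-1,6-dioxaspiro[4.4]nonane epimerises under acid, so both C5 epimers are expected in step 6; the (5S) epimer is carried on and the (5R) epimer is returned to the equilibration.

**Step 1**
Reactants: 1 (R)-5-(hydroxymethyl)dihydrofuran-2(3H)-one
Product: 2 [(2R)-5-oxotetrahydrofuran-2-yl]methyl 4-methylbenzenesulfonate
Conditions: TsCl, pyridine, CH2Cl2, 0 °C → rt
Reagents that add atoms: p-toluenesulfonyl chloride, Cc1ccc(cc1)S(Cl)(=O)=O
Why: Sulfonylation of the primary alcohol (tosylation) should proceed without touching the lactone or the stereocenter.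

**Step 2**
Reactants: 2 [(2R)-5-oxotetrahydrofuran-2-yl]methyl 4-methylbenzenesulfonate; 3 5-bromopent-1-ene
Product: 6 (S)-5-(hex-5-en-1-yl)dihydrofuran-2(3H)-one, via pent-4-enylmagnesium bromide 4 (not isolated), via bromomagnesium dipentenylcuprate 5 (not isolated)
Conditions: 3, Mg, THF, rt; CuI (0.5 equiv per Grignard reagent), −40 °C; then 2, −40 → −20 °C; aq. NH4Cl
Reagents that add atoms: none
Why: Substitution of the primary tosylate by a magnesium dialkylcuprate (cuprate alkylation) should be faster at low temperature than attack on the lactone carbonyl; the stereocenter is not touched and becomes (S) only because the ring CH2 now outranks the side chain.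

**Step 3**
Reactants: 7 ethanol
Product: 8 ethyl N,N-diisopropylcarbamate
Conditions: iPr2NCOCl, pyridine, 90 °C
Reagents that add atoms: N,N-diisopropylcarbamoyl chloride, CC(C)N(C(C)C)C(Cl)=O
Why: O-Carbamoylation of the alcohol installs the hindered carbamate that directs and stabilises α-lithiation and resists nucleophiles.

**Step 4**
Reactants: 8 ethyl N,N-diisopropylcarbamate; 9 phenyl vinyl sulfone; 6 (S)-5-(hex-5-en-1-yl)dihydrofuran-2(3H)-one
Product: 12 (2S,8S)-8-hydroxy-5-oxo-4-(phenylsulfonyl)tetradec-13-en-2-yl N,N-diisopropylcarbamate (both C4 epimers), via lithiated carbamate 10 (not isolated), via lithiated sulfone 11 (not isolated)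
Conditions: 8 (2.3 equiv), sBuLi (2.2 equiv), (+)-sparteine (2.3 equiv), Et2O, −78 °C, 5 h; 9 (2.1 equiv) in THF added slowly, −78 °C; 6 (1.0 equiv) in THF, −78 → −40 °C; AcOH, then aq. NH4Cl
Reagents that add atoms: none
Why: Proposed new method: a sparteine-bound α-carbamoyloxy alkyllithium has not been used as the first nucleophile of a vinyl sulfone three-component coupling, but each half is established reactivity, the closest known reaction type being conjugate addition of an organolithium to a vinyl sulfone with trapping of the α-sulfonyl carbanion by an acyl electrophile. Lithiated carbamate 10 attacks the β-carbon of 9 to make the C7–C8 bond, and the α-sulfonyl carbanion 11 so formed attacks the lactone carbonyl of 6 to make the C9–C5 bond; ring A opens to the alkoxide, and the acidic β-keto sulfone is deprotonated at once by the second equivalent of 11, which prevents a second addition. No ring is closed in this step (12 may rest as its five-membered lactol by reversible 5-exo-trig addition of the C2 hydroxyl to the ketone). The new C7 stereocenter is reagent-controlled: (+)-sparteine directs removal of the pro-R hydrogen of 8 and the configurationally stable lithium compound is expected to be substituted with retention, giving (S); the sulfonyl-bearing carbon forms without control and is erased in step 5, and C2 is untouched. The step needs 1,4-addition to outrun anionic oligomerisation of 9 and needs attack at the lactone instead of the carbamate; slow addition of 9 to the more nucleophilic secondary alkyllithium at −78 °C, the low nucleophilicity of the sulfone-stabilised carbanion towards 9 and the shielding of the carbamate carbonyl by two isopropyl groups should secure both.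

**Step 5**
Reactants: 12 (2S,8S)-8-hydroxy-5-oxo-4-(phenylsulfonyl)tetradec-13-en-2-yl N,N-diisopropylcarbamate
Product: 14 (2S)-4-[(5S)-5-(hex-5-en-1-yl)-2-methoxytetrahydrofuran-2-yl]butan-2-yl N,N-diisopropylcarbamate (both anomers), via hydroxy ketone 13 (not isolated)
Conditions: SmI2 (3 equiv), THF/MeOH, −78 °C; then HC(OMe)3, CSA, MeOH, 0 °C → rt; Et3N
Reagents that add atoms: methanol, CO
Why: Reductive desulfonylation of the β-keto sulfone by two single-electron transfers from SmI2 (samarium enolate protonated by MeOH) followed by acid-catalysed cyclic ketalization of the γ-hydroxy ketone should remove the sulfonyl helper and mask the ketone against hydride.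

**Step 6**
Reactants: 14 (2S)-4-[(5S)-5-(hex-5-en-1-yl)-2-methoxytetrahydrofuran-2-yl]butan-2-yl N,N-diisopropylcarbamate
Product: 16 (2S,5S,7S)-2-(hex-5-en-1-yl)-7-methyl-1,6-dioxaspiro[4.4]nonane, via ketal alcohol 15 (not isolated)
Conditions: LiAlH4, THF, reflux; 0 °C, then 1 M aq. HCl/THF, rt; chromatography, (5R) epimer returned to 1 M aq. HCl/THF
Reagents that add atoms: none
Why: Hydride cleavage of the carbamate (LiAlH4 reduction) frees the C7 alcohol, and acid then ionises the methyl ketal to the oxocarbenium ion that this alcohol traps (thermodynamic spiroketalization), so the spiro centre is set by equilibration, separation of the (5S) epimer and recycling of the other.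

**Step 7**
Reactants: 17 3,5-dimethoxybenzaldehyde
Product: 18 2-bromo-3,5-dimethoxybenzaldehyde
Conditions: NBS, MeCN, 0 °C → rt
Reagents that add atoms: N-bromosuccinimide, BrN1C(=O)CCC1=O
Why: Electrophilic aromatic bromination should occur at C2, which is ortho to one methoxy group and para to the other and less hindered than the position between the two methoxy groups.

**Step 8**
Reactants: 16 (2S,5S,7S)-2-(hex-5-en-1-yl)-7-methyl-1,6-dioxaspiro[4.4]nonane; 18 2-bromo-3,5-dimethoxybenzaldehyde
Product: 22 (1S)-1-(2-bromo-3,5-dimethoxyphenyl)-7-[(2S,5S,7S)-7-methyl-1,6-dioxaspiro[4.4]nonan-2-yl]heptan-1-ol, via alkyldiethylborane 19 (not isolated), via dialkylzinc 20 (not isolated), via mixed alkylzinc 21 (not isolated)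
Conditions: 16 (1.3 equiv), Et2BH (from BH3·SMe2 and Et3B), 0 °C → rt; Et2Zn, 0 °C, volatiles removed in vacuo; Zn(CH2SiMe3)2, toluene; then Ti(OiPr)4, (1R,2R)-1,2-bis(trifluoromethanesulfonamido)cyclohexane (8 mol%), 18, toluene, −20 °C; aq. NH4Cl
Reagents that add atoms: none
Why: Anti-Markovnikov hydroboration, boron–zinc exchange and catalytic enantioselective alkylzinc addition to the aldehyde (Ti(OiPr)4/bis-sulfonamide catalysis, with (trimethylsilyl)methyl as the non-transferred group) should deliver the alkyl group to the Si face and give the (S) carbinol under ligand control, independent of the remote spiroketal.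

**Step 9**
Reactants: 22 (1S)-1-(2-bromo-3,5-dimethoxyphenyl)-7-[(2S,5S,7S)-7-methyl-1,6-dioxaspiro[4.4]nonan-2-yl]heptan-1-ol
Product: 23 (3S)-5,7-dimethoxy-3-{6-[(2S,5S,7S)-7-methyl-1,6-dioxaspiro[4.4]nonan-2-yl]hexyl}-2-benzofuran-1(3H)-one
Conditions: Pd(OAc)2 (5 mol%), Xantphos (6 mol%), CO (1 atm), K2CO3, toluene, 100 °C
Reagents that add atoms: carbon monoxide, [C-]#[O+]
Why: Palladium-catalysed carbonylative lactonization (oxidative addition of zerovalent palladium into the aryl bromide, CO insertion, intramolecular alkoxycarbonylation by the benzylic hydroxyl) should close the phthalide under basic conditions that leave the carbinol and spiroketal centres untouched.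

**Compound list**

1 | (R)-5-(hydroxymethyl)dihydrofuran-2(3H)-one | OC[C@H]1CCC(=O)O1 | starting material
2 | [(2R)-5-oxotetrahydrofuran-2-yl]methyl 4-methylbenzenesulfonate | Cc1ccc(cc1)S(=O)(=O)OC[C@H]1CCC(=O)O1 | intermediate
3 | 5-bromopent-1-ene | BrCCCC=C | starting material
4 | pent-4-enylmagnesium bromide | C=CCCC[Mg]Br | intermediate (not isolated)
5 | bromomagnesium bis(pent-4-enyl)cuprate | C=CCCC[Cu-]CCCC=C.[Mg+]Br | intermediate (not isolated)
6 | (S)-5-(hex-5-en-1-yl)dihydrofuran-2(3H)-one | C=CCCCC[C@H]1CCC(=O)O1 | intermediate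
7 | ethanol | CCO | starting material
8 | ethyl N,N-diisopropylcarbamate | CCOC(=O)N(C(C)C)C(C)C | intermediate
9 | phenyl vinyl sulfone | C=CS(=O)(=O)c1ccccc1 | starting material
10 | (R)-1-lithioethyl N,N-diisopropylcarbamate (sparteine complex) | C[C@H](OC(=O)N(C(C)C)C(C)C)[Li] | intermediate (not isolated)
11 | (2S)-4-lithio-4-(phenylsulfonyl)butan-2-yl N,N-diisopropylcarbamate | C[C@H](OC(=O)N(C(C)C)C(C)C)CC([Li])S(=O)(=O)c1ccccc1 | intermediate (not isolated)
12 | (2S,8S)-8-hydroxy-5-oxo-4-(phenylsulfonyl)tetradec-13-en-2-yl N,N-diisopropylcarbamate (C4 epimers) | C[C@H](OC(=O)N(C(C)C)C(C)C)CC(S(=O)(=O)c1ccccc1)C(=O)CC[C@@H](O)CCCCC=C | intermediate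
13 | (2S,8S)-8-hydroxy-5-oxotetradec-13-en-2-yl N,N-diisopropylcarbamate | C[C@H](OC(=O)N(C(C)C)C(C)C)CCC(=O)CC[C@@H](O)CCCCC=C | intermediate (not isolated)
14 | (2S)-4-[(5S)-5-(hex-5-en-1-yl)-2-methoxytetrahydrofuran-2-yl]butan-2-yl N,N-diisopropylcarbamate (anomers) | C[C@H](OC(=O)N(C(C)C)C(C)C)CCC1(OC)CC[C@H](CCCCC=C)O1 | intermediate
15 | (2S)-4-[(5S)-5-(hex-5-en-1-yl)-2-methoxytetrahydrofuran-2-yl]butan-2-ol | C[C@H](O)CCC1(OC)CC[C@H](CCCCC=C)O1 | intermediate (not isolated)
16 | (2S,5S,7S)-2-(hex-5-en-1-yl)-7-methyl-1,6-dioxaspiro[4.4]nonane | C=CCCCC[C@H]1CC[C@]2(CC[C@H](C)O2)O1 | intermediate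
17 | 3,5-dimethoxybenzaldehyde | COc1cc(C=O)cc(OC)c1 | starting material
18 | 2-bromo-3,5-dimethoxybenzaldehyde | COc1cc(OC)c(Br)c(C=O)c1 | intermediate
19 | diethyl{6-[(2S,5S,7S)-7-methyl-1,6-dioxaspiro[4.4]nonan-2-yl]hexyl}borane | CCB(CC)CCCCCC[C@H]1CC[C@]2(CC[C@H](C)O2)O1 | intermediate (not isolated)
20 | bis{6-[(2S,5S,7S)-7-methyl-1,6-dioxaspiro[4.4]nonan-2-yl]hexyl}zinc | [Zn](CCCCCC[C@H]1CC[C@]2(CC[C@H](C)O2)O1)CCCCCC[C@H]1CC[C@]2(CC[C@H](C)O2)O1 | intermediate (not isolated)
21 | {6-[(2S,5S,7S)-7-methyl-1,6-dioxaspiro[4.4]nonan-2-yl]hexyl}[(trimethylsilyl)methyl]zinc | C[Si](C)(C)C[Zn]CCCCCC[C@H]1CC[C@]2(CC[C@H](C)O2)O1 | intermediate (not isolated)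
22 | (1S)-1-(2-bromo-3,5-dimethoxyphenyl)-7-[(2S,5S,7S)-7-methyl-1,6-dioxaspiro[4.4]nonan-2-yl]heptan-1-ol | COc1cc(OC)c(Br)c(c1)[C@@H](O)CCCCCC[C@H]1CC[C@]2(CC[C@H](C)O2)O1 | intermediate
23 | (3S)-5,7-dimethoxy-3-{6-[(2S,5S,7S)-7-methyl-1,6-dioxaspiro[4.4]nonan-2-yl]hexyl}-2-benzofuran-1(3H)-one | COc1cc(OC)c2c(c1)[C@H](CCCCCC[C@H]1CC[C@]3(CC[C@H](C)O3)O1)OC2=O | target

**Step count and risks**

Total step count: 9. Longest linear sequence: 7 steps (1, 2, 4, 5, 6, 8, 9).

Step 4 (bears the label) is the most likely to fail. Carbanion 11 may start anionic oligomerisation of the vinyl sulfone, the lithiated carbon may lose or invert its configuration during the conjugate addition, the carbamoyl group may shift onto the sulfonyl carbanion, and proton transfer from the lactone α-position may compete with acylation. The fallback uses known chemistry, gives up the one-operation union and builds the C8–C9 bond instead; it sets out from 6 and returns at 16. Methyl phenyl sulfone is lithiated (nBuLi, THF, −78 °C) to (phenylsulfonyl)methyllithium F1, which opens commercial (S)-propylene oxide at its CH2 (BF3·OEt2, −78 °C) to give (S)-4-(phenylsulfonyl)butan-2-ol F2, so that C7 comes from the epoxide. Double deprotonation (nBuLi, 2 equiv per F2, THF, −78 → −20 °C) gives the C,O-dilithio derivative F3, which is used in twofold amount to acylate lactone 6 to (2S,8S)-2,8-dihydroxy-4-(phenylsulfonyl)tetradec-13-en-5-one F4. SmI2 in THF/MeOH at −78 °C removes the sulfonyl group to give (2S,8S)-2,8-dihydroxytetradec-13-en-5-one F5, and 1 M aqueous HCl in THF closes both rings to 16 with the same equilibration and recycling of the spiro epimer.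

Step 8 is the next most likely to fail. Boron–zinc exchange may be incomplete or the zinc ligands may scramble so that ethyl or (trimethylsilyl)methyl groups transfer, facial selectivity may be poor with the ortho-brominated electron-rich aldehyde, and the Lewis acids may epimerise the spiro centre. The fallback sets the carbinol by reagent-controlled ketone reduction; it sets out from 16 and returns at 22. Hydroboration of 16 with 9-BBN in THF gives the B-alkyl-9-borabicyclo[3.3.1]nonane F6, and iodinolysis (I2, NaOMe, MeOH, 0 °C) gives (2S,5S,7S)-2-(6-iodohexyl)-7-methyl-1,6-dioxaspiro[4.4]nonane F7. Iodine–lithium exchange (tBuLi, 2 equiv, Et2O/pentane, −78 °C) gives the alkyllithium F8, which is added to aldehyde 18 at −78 °C to give 1-(2-bromo-3,5-dimethoxyphenyl)-7-[(2S,5S,7S)-7-methyl-1,6-dioxaspiro[4.4]nonan-2-yl]heptan-1-ol as both C1 epimers F9. Dess–Martin periodinane (NaHCO3, CH2Cl2) gives 1-(2-bromo-3,5-dimethoxyphenyl)-7-[(2S,5S,7S)-7-methyl-1,6-dioxaspiro[4.4]nonan-2-yl]heptan-1-one F10, and CBS reduction ((R)-2-methyl-CBS-oxazaborolidine, BH3·SMe2, THF, −20 °C) should give 22.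

Step 2 is the third risk. The cuprate may attack the lactone carbonyl, and the tosylate may be reduced or eliminated instead of substituted. The fallback replaces tosylate substitution by epoxide opening; it sets out from 2 and returns at 6. K2CO3 in MeOH opens the lactone and the liberated alkoxide displaces the tosylate to give methyl (R)-3-(oxiran-2-yl)propanoate F11. Grignard reagent 4 with CuI (10 mol%) in THF at −30 °C opens the epoxide at its CH2 to give methyl (S)-4-hydroxydec-9-enoate F12, which lactonizes with TsOH (cat.) in toluene to 6.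

**Further compounds**

F1 | step 4 | (phenylsulfonyl)methyllithium | [Li]CS(=O)(=O)c1ccccc1
F2 | step 4 | (S)-4-(phenylsulfonyl)butan-2-ol | C[C@H](O)CCS(=O)(=O)c1ccccc1
F3 | step 4 | C,O-dilithio derivative of (S)-4-(phenylsulfonyl)butan-2-ol | C[C@H](O[Li])CC([Li])S(=O)(=O)c1ccccc1
F4 | step 4 | (2S,8S)-2,8-dihydroxy-4-(phenylsulfonyl)tetradec-13-en-5-one (C4 epimers) | C[C@H](O)CC(S(=O)(=O)c1ccccc1)C(=O)CC[C@@H](O)CCCCC=C
F5 | step 4 | (2S,8S)-2,8-dihydroxytetradec-13-en-5-one | C[C@H](O)CCC(=O)CC[C@@H](O)CCCCC=C
F6 | step 8 | 9-{6-[(2S,5S,7S)-7-methyl-1,6-dioxaspiro[4.4]nonan-2-yl]hexyl}-9-borabicyclo[3.3.1]nonane | C1CCC2CCCC1B2CCCCCC[C@H]1CC[C@]2(CC[C@H](C)O2)O1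
F7 | step 8 | (2S,5S,7S)-2-(6-iodohexyl)-7-methyl-1,6-dioxaspiro[4.4]nonane | ICCCCCC[C@H]1CC[C@]2(CC[C@H](C)O2)O1
F8 | step 8 | {6-[(2S,5S,7S)-7-methyl-1,6-dioxaspiro[4.4]nonan-2-yl]hexyl}lithium | [Li]CCCCCC[C@H]1CC[C@]2(CC[C@H](C)O2)O1
F9 | step 8 | 1-(2-bromo-3,5-dimethoxyphenyl)-7-[(2S,5S,7S)-7-methyl-1,6-dioxaspiro[4.4]nonan-2-yl]heptan-1-ol (C1 epimers) | COc1cc(OC)c(Br)c(c1)C(O)CCCCCC[C@H]1CC[C@]2(CC[C@H](C)O2)O1
F10 | step 8 | 1-(2-bromo-3,5-dimethoxyphenyl)-7-[(2S,5S,7S)-7-methyl-1,6-dioxaspiro[4.4]nonan-2-yl]heptan-1-one | COc1cc(OC)c(Br)c(c1)C(=O)CCCCCC[C@H]1CC[C@]2(CC[C@H](C)O2)O1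
F11 | step 2 | methyl (R)-3-(oxiran-2-yl)propanoate | COC(=O)CC[C@@H]1CO1
F12 | step 2 | methyl (S)-4-hydroxydec-9-enoate | COC(=O)CC[C@@H](O)CCCCC=C
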